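## Analysis of the target

Target 19 is (1R,4R,5R)-1-[(E)-heptadec-12-en-1-yl]cyclohex-2-ene-1,4,5-triol. It is a single cyclohexene ring with a tertiary allylic carbinol at C1 (which also carries the C17 chain), the C2=C3 double bond, a secondary allylic carbinol at C4, a secondary carbinol at C5 and a C6 methylene. The 4,5-diol is trans. The C1 hydroxyl is cis to the C4 hydroxyl and trans to the C5 hydroxyl, so in the half-chair with a diequatorial diol the C1 hydroxyl is pseudoaxial and the chain pseudoequatorial. The chain holds one isolated E double bond (C12′=C13′), which rules out late hydrogenation, uncontrolled metathesis and excess electrophilic oxidant. The sensitive group is the tertiary allylic alcohol next to a second allylic alcohol: acid ionises C1–O and loss of two molecules of water aromatises the ring, so the free triol has to be released under neutral or basic conditions. The hard problem is C1: a fully substituted carbinol carbon that is 1,3 and 1,4 to the only other stereocenters, so a carbonyl addition at C1 has no dependable control element. The feature the route is built on is the array C1′–C1(OH)–C6H2–C5H(OH)–C4H(OH). Atom for atom, and with the same absolute configuration at C1, C4 and C5, it is the array C7–C1(OH)–C6H2–C5H(OH)–C4H(OH) of (−)-quinic acid 7. The carboxyl carbon C7 of 7 becomes C1′ of the chain, and the C2H2–C3H(OH) unit of 7 becomes the C2=C3 alkene.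

## Retrosynthetic reasoning

19 from 17: the C2=C3 double bond is made last, by syn-elimination of selenoxide 18 formed from the saturated triol selenide 17. No skeletal bond is cut here. The gain is that the acid-sensitive tertiary allylic alcohol appears only in the final, non-acidic operation. The forward step must eliminate toward C2 and not toward the carbinol carbon C4.

17 from 16: the trans-4,5-diol is unmasked from its butane-2,3-diacetal by aqueous acid while the ring is still saturated and C1–O is an ordinary tertiary alcohol. The forward step must cleave the acetal without touching C1, the chain alkene or the selenide.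

16 from 14 and 15 (key disconnection): the C1′–C2′ bond of the chain is cut, two atoms away from the ring, and not the C1–C1′ bond at the ring. The electrophile is spiro-epoxide 14, in which C1′ is the old carboxyl carbon of 7 and the C1–O bond is the one 7 was born with. The nucleophile is the C16 Grignard reagent 15. The full carbon skeleton is assembled in this step and no stereocenter has to be created. The forward step must open the epoxide only at its CH2 terminus.

14 from 12 from 11: the epoxide comes from the 1,2-diol 12 by sulfonylation of the primary hydroxyl and closure through tosylate 13. Diol 12 comes from reduction of the α-hydroxy ester 11. C1–O is never broken.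

11 from 9 from 7: selenium is placed at C3 by SN2 displacement of the axial triflate 10 while C1–OH is still a hindered, unreactive α-hydroxy ester hydroxyl. Compound 9 is available from 7 in one operation (through methyl ester 8), because the diacetal bridges only the diequatorial trans-4,5-diol and leaves 3-OH free. This is what singles out the one hydroxyl of 7 that the target does not contain.

15 from 6 from 5 from 4 from 1 and 2: the chain alkene is set as E before the coupling, by dissolving-metal reduction of alkyne 4. Alkyne 4 is the alkylation product of acetylide 3 (from 1) with bromo alcohol 2.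

## Alternatives that were turned down

Alternative 1: the textbook route cuts C1–C1′. Quinic acid 7 is degraded to the enone A1 ((4R,5R)-4,5-O-BDA-4,5-dihydroxycyclohex-2-en-1-one, C7 excised by diol cleavage), and the C17 Grignard reagent A2 adds 1,2 to the carbonyl to give the protected target A3. It was turned down for three reasons.
- The step creates C1, the hardest stereocenter, under substrate control with nothing to direct it. In the conformationally locked, trans-fused A1 the C5 oxygen is equatorial and both faces are open. The stereoelectronically preferred axial attack puts the chain axial and gives the C1 epimer A4, whereas the target needs equatorial attack.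
- A3 is a tertiary allylic alcohol that still carries a protecting group removable only by strong acid.
- Four steps are spent deleting C7 and the C1 stereocenter of 7, only to rebuild both in one uncontrolled step.

Alternative 2: a suprafacial 1,3-transposition. From (−)-shikimic acid A5 the chain is built on the carboxyl carbon to give the allylic alcohol A6 (1-alkylcyclohex-1-en-3-ol, 4,5-O-BDA). Hydroxyl-directed epoxidation (VO(acac)2, t-BuOOH) to the syn-epoxy alcohol A7, sulfonylation and reductive elimination would move the oxygen from C3 to C1 with transfer of configuration. It was turned down because the C1 oxygen that 7 already holds has to be created in three extra steps. The chain would also have to be joined at an allylic carbon, where organocopper reagents choose between SN2 and SN2′. The one-step catalytic variant (Ph3SiOReO3) is an equilibrium that favours the trisubstituted alkene and secondary alcohol, that is A6. The diacetal would again have to leave from a tertiary allylic alcohol.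

Alternative 3: dearomatisation and enzymatic desymmetrisation. Phenol A8 is oxidised to the prochiral para-quinol A9. An ene-reductase (old-yellow-enzyme class) reduces one of the two enantiotopic enone double bonds to the (R)-enone A10. α′-Hydroxylation of the ketone and 1,2-reduction would complete the triol. It was turned down because the enzyme sets C1 only. C5 and C4 must then be set by an enolate oxidation 1,3 to the quaternary carbon and a hydride reduction next to the new hydroxyl, two substrate-controlled steps without a dependable bias. A C17 lipid chain is also a poor substrate for an aqueous enzymatic step, and quinols of type A9 are prone to dienone–phenol rearrangement. That is three stereochemical risks against none.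

Key step: step 8

Remark: ring positions of all intermediates carry quinic acid numbering (C1 carbinol carbon, C7 its exocyclic carbon). "BDA" is the (2S,3S)-2,3-dimethoxybutane-2,3-diyl bridge on O4 and O5. Compounds 1, 2 and 7 are taken as commercial.

## Route

Step 1
Reactants: 1 1-hexyne; 2 10-bromodecan-1-ol
Product: 4 hexadec-11-yn-1-ol, via hex-1-yn-1-yllithium 3 (not isolated)
Conditions: 1 (2.5 equiv), n-BuLi (2.4 equiv), THF, −78 → 0 °C; then 2, DMPU, 0 °C → rt; aq NH4Cl
Reagents that add atoms: none
Why: Acetylide alkylation (SN2) at the primary bromide; the first equivalent of 3 deprotonates the hydroxyl of 2 and the resulting lithium alkoxide is a much poorer nucleophile than the acetylide in THF/DMPU.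

Step 2
Reactants: 4 hexadec-11-yn-1-ol
Product: 5 (E)-hexadec-11-en-1-ol
Conditions: Na, NH3 (l), THF, −33 °C; then NH4Cl
Reagents that add atoms: none
Why: Dissolving-metal reduction of an internal alkyne; the vinyl radical anion relaxes to the trans geometry before protonation, which sets the E double bond, and the isolated alkene and the alkoxide are not reduced further.

Step 3
Reactants: 5 (E)-hexadec-11-en-1-ol
Product: 6 (E)-16-bromohexadec-5-ene
Conditions: CBr4, PPh3, CH2Cl2, 0 °C
Reagents that add atoms: carbon tetrabromide, BrC(Br)(Br)Br
Why: Appel reaction; SN2 displacement of the alkoxyphosphonium at a primary carbon under neutral conditions leaves the E alkene untouched.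

Step 4
Reactants: 7 (−)-quinic acid, (1S,3R,4S,5R)-1,3,4,5-tetrahydroxycyclohexane-1-carboxylic acid
Product: 9 methyl (1S,3R,4R,5R)-1,3-dihydroxy-4,5-[(2S,3S)-2,3-dimethoxybutane-2,3-diylbis(oxy)]cyclohexane-1-carboxylate (4,5-O-BDA methyl quinate; 1-OH and 3-OH cis and axial), via methyl quinate 8 (not isolated)
Conditions: butane-2,3-dione, HC(OMe)3, MeOH, camphorsulfonic acid (cat.), reflux
Reagents that add atoms: butane-2,3-dione, CC(=O)C(C)=O; methanol, CO; trimethyl orthoformate, COC(OC)OC
Why: Fischer esterification and trans-selective diacetalisation in one pot; only the diequatorial 4,5-diol can be bridged by the chair 1,4-dioxane with both methoxy groups axial (anomeric control of the two acetal carbons), so 3-OH and 1-OH stay free and no ring stereocenter is touched.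

Step 5
Reactants: 9 4,5-O-BDA methyl quinate
Product: 11 methyl (1R,3S,4S,5R)-1-hydroxy-3-(phenylselanyl)-4,5-O-BDA-cyclohexane-1-carboxylate (PhSe equatorial, trans to 1-OH and to O4), via axial C3 trifluoromethanesulfonate 10 (not isolated)
Conditions: Tf2O (1.1 equiv), pyridine, CH2Cl2, −30 °C; then PhSeSePh/NaBH4 (PhSeNa, 2 equiv), EtOH–THF, 0 °C → rt
Reagents that add atoms: diphenyl diselenide, c1ccccc1[Se][Se]c1ccccc1
Why: The secondary 3-OH is triflated while the tertiary α-hydroxy-ester hydroxyl is inert; the soft, weakly basic selenolate then displaces the axial triflate along the unhindered equatorial trajectory (SN2, inversion). The C3 configuration so set is of no consequence later because C3 becomes sp2.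

Step 6
Reactants: 11 selenide ester
Product: 12 (1R,3S,4S,5R)-1-(hydroxymethyl)-3-(phenylselanyl)-4,5-O-BDA-cyclohexan-1-ol
Conditions: NaBH4, EtOH, 0 °C → rt
Reagents that add atoms: none
Why: Hydroxyl-assisted borohydride reduction of an α-hydroxy ester to the 1,2-diol; selenide and diacetal are inert and no stereocenter is involved.

Step 7
Reactants: 12 diol
Product: 14 spiro-epoxide, (1R,3S,4S,5R)-1,7-anhydro derivative of 12 (oxirane oxygen on C1 on the face of the former 1-OH, oxirane CH2 = C7), via primary p-toluenesulfonate 13 (not isolated)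
Conditions: TsCl, Et3N, DMAP (cat.), CH2Cl2, 0 °C → rt; then K2CO3, MeOH, rt
Reagents that add atoms: none
Why: The primary hydroxyl is sulfonylated in preference to the tertiary one, and the tertiary alkoxide closes the oxirane by intramolecular Williamson displacement at C7 (3-exo-tet); the C1–O bond is not broken, so C1 keeps its configuration.

Step 8
Reactants: 6 (E)-16-bromohexadec-5-ene; 14 spiro-epoxide
Product: 16 (1R,3S,4S,5R)-1-[(E)-heptadec-12-en-1-yl]-3-(phenylselanyl)-4,5-O-BDA-cyclohexan-1-ol, via (E)-hexadec-11-en-1-ylmagnesium bromide 15 (not isolated)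
Conditions: 6, Mg, THF, rt (gives 15, 1.5 equiv); CuI (10 mol %), THF, −30 °C, then 14, −30 → 0 °C; aq NH4Cl
Reagents that add atoms: none
Why: Grignard reagent 15 transmetalates to CuI to give an alkylcuprate of monovalent copper, which attacks the unsubstituted oxirane carbon C7 in an SN2-type oxidative addition anti to the C7–O bond; reductive elimination from the trivalent copper intermediate forms the C7–C(chain) bond, the C1′–C2′ bond of the target. The closest known reaction type is the CuI-catalysed opening of 2,2-disubstituted terminal epoxides by primary alkyl Grignard reagents to give tertiary alcohols. No ring is closed and no stereocenter is created: the C1–O bond inherited from 7 is a spectator, so C1, C4 and C5 arrive with the configuration of the chiral pool. The selectivity needed is regiochemical (CH2 against the fully substituted C1) and is secured by the steric difference between the two oxirane carbons, and by the cuprate pathway being faster than Lewis-acid opening at C1. Chemoselectivity is secured by the substrate: it has no acidic hydrogen, the diacetal and the aryl alkyl selenide do not react with Grignard reagents or cuprates at or below 0 °C, and the alkene of 15 is isolated and inert. In one operation the step joins the C16 chain to the C7 core and completes the carbon skeleton of 19.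

Step 9
Reactants: 16 coupled diacetal
Product: 17 (1R,3R,4S,5S)-1-[(E)-heptadec-12-en-1-yl]-5-(phenylselanyl)cyclohexane-1,3,4-triol (quinic numbering: 1-OH and 4-OH up, 5-OH and 3-SePh down)
Conditions: CF3CO2H–H2O (9:1), 0 °C → rt, short contact; toluene co-evaporation; NaHCO3, MeOH
Reagents that add atoms: none
Why: Acid hydrolysis of the butane-2,3-diacetal proceeds by cleavage at the acetal carbons, so the C4–O and C5–O bonds and their configurations are retained. The tertiary C1–OH is not yet allylic and its ionisation is slowed by the two γ-heteroatoms, the diequatorial trans β-hydroxy selenide cannot reach the antiperiplanar geometry needed for selenium participation, and short contact keeps addition of the acid to the chain alkene negligible.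

Step 10
Reactants: 17 triol selenide
Product: 19 (1R,4R,5R)-1-[(E)-heptadec-12-en-1-yl]cyclohex-2-ene-1,4,5-triol, via selenoxide 18 (not isolated)
Conditions: mCPBA (1.0 equiv), THF, −78 °C; then i-Pr2NH, −78 °C → rt
Reagents that add atoms: none
Why: Selenium is oxidised at −78 °C far faster than either alkene is epoxidised, and on warming the selenoxide undergoes syn-elimination. As with every trans β-hydroxy selenoxide, elimination goes away from the carbinol carbon C4 toward the C2 hydrogen cis to selenium, giving the allylic alcohol and not the enol. The amine buffers the medium and traps benzeneselenenic acid, and no stereocenter is touched.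

## Compound list

1 | 1-hexyne | CCCCC#C | starting material
2 | 10-bromodecan-1-ol | OCCCCCCCCCCBr | starting material
3 | hex-1-yn-1-yllithium | CCCCC#C[Li] | intermediate
4 | hexadec-11-yn-1-ol | CCCCC#CCCCCCCCCCCO | intermediate
5 | (E)-hexadec-11-en-1-ol | CCCC/C=C/CCCCCCCCCCO | intermediate
6 | (E)-16-bromohexadec-5-ene | CCCC/C=C/CCCCCCCCCCBr | intermediate
7 | (−)-quinic acid, (1S,3R,4S,5R)-1,3,4,5-tetrahydroxycyclohexane-1-carboxylic acid | OC(=O)[C@]1(O)C[C@@H](O)[C@@H](O)[C@H](O)C1 | starting material
8 | methyl quinate, methyl (1S,3R,4S,5R)-1,3,4,5-tetrahydroxycyclohexane-1-carboxylate | COC(=O)[C@]1(O)C[C@@H](O)[C@@H](O)[C@H](O)C1 | intermediate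
9 | methyl (1S,3R,4R,5R)-1,3-dihydroxy-4,5-[(2S,3S)-2,3-dimethoxybutane-2,3-diylbis(oxy)]cyclohexane-1-carboxylate | COC(=O)[C@]1(O)C[C@@H](O)[C@H]2O[C@](C)(OC)[C@@](C)(OC)O[C@@H]2C1 | intermediate
10 | (1R,3R,4S,5R) 3-O-trifluoromethanesulfonate of 9 (triflate axial) | COC(=O)[C@]1(O)C[C@@H](OS(=O)(=O)C(F)(F)F)[C@H]2O[C@](C)(OC)[C@@](C)(OC)O[C@@H]2C1 | intermediate
11 | methyl (1R,3S,4S,5R)-1-hydroxy-3-(phenylselanyl)-4,5-O-BDA-cyclohexane-1-carboxylate | COC(=O)[C@]1(O)C[C@H]([Se]c3ccccc3)[C@H]2O[C@](C)(OC)[C@@](C)(OC)O[C@@H]2C1 | intermediate
12 | (1R,3S,4S,5R)-1-(hydroxymethyl)-3-(phenylselanyl)-4,5-O-BDA-cyclohexan-1-ol | OC[C@]1(O)C[C@H]([Se]c3ccccc3)[C@H]2O[C@](C)(OC)[C@@](C)(OC)O[C@@H]2C1 | intermediate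
13 | primary p-toluenesulfonate of 12 (C7–OTs, 1-OH free) | Cc4ccc(cc4)S(=O)(=O)OC[C@]1(O)C[C@H]([Se]c3ccccc3)[C@H]2O[C@](C)(OC)[C@@](C)(OC)O[C@@H]2C1 | intermediate
14 | spiro-epoxide, (1R,3S,4S,5R)-1,7-anhydro-3-(phenylselanyl)-4,5-O-BDA derivative of 12 | C4O[C@]45C[C@H]([Se]c3ccccc3)[C@H]2O[C@](C)(OC)[C@@](C)(OC)O[C@@H]2C5 | intermediate
15 | (E)-hexadec-11-en-1-ylmagnesium bromide | CCCC/C=C/CCCCCCCCCC[Mg]Br | intermediate
16 | (1R,3S,4S,5R)-1-[(E)-heptadec-12-en-1-yl]-3-(phenylselanyl)-4,5-O-BDA-cyclohexan-1-ol | CCCC/C=C/CCCCCCCCCCC[C@]1(O)C[C@H]([Se]c3ccccc3)[C@H]2O[C@](C)(OC)[C@@](C)(OC)O[C@@H]2C1 | intermediate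
17 | (1R,3R,4S,5S)-1-[(E)-heptadec-12-en-1-yl]-5-(phenylselanyl)cyclohexane-1,3,4-triol | CCCC/C=C/CCCCCCCCCCC[C@]1(O)C[C@H]([Se]c2ccccc2)[C@@H](O)[C@H](O)C1 | intermediate
18 | selenoxide of 17 (both configurations at selenium) | CCCC/C=C/CCCCCCCCCCC[C@]1(O)C[C@H]([Se](=O)c2ccccc2)[C@@H](O)[C@H](O)C1 | intermediate
19 | (1R,4R,5R)-1-[(E)-heptadec-12-en-1-yl]cyclohex-2-ene-1,4,5-triol | CCCC/C=C/CCCCCCCCCCC[C@]1(O)C=C[C@@H](O)[C@H](O)C1 | target

## Step count and risk

Total step count: 10 (steps 1–3 for the chain, steps 4–10 for the core and endgame). Longest linear sequence: 7 steps (steps 4–10, from 7).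

Least certain steps:

Step 8 (key step). What may go wrong: alkyl transfer from copper to the CH2 next to a fully substituted carbon is slow, and the soft selenide can tie up the monovalent copper. MgBr2 in the Grignard solution then has time to open the oxirane to a bromohydrin, or to isomerise it by a Meinwald-type hydride shift. Fallback: take selenium out of the coupling. The fallback sets out from 9 and returns at 16. NaBH4 reduction of 9 gives the selenium-free triol F1. Selective tosylation of its primary hydroxyl gives the tosylate F2, and K2CO3 in MeOH closes it to the hydroxy epoxide F3. F3 is opened with 15 and CuI (one further equivalent of 15 serves as base for the 3-OH) to give the chain-bearing diol F4. Its secondary 3-OH is then triflated to the triflate F5, which is displaced by PhSeNa to give 16.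

Step 9. What may go wrong: before the diacetal is fully cleaved, the acid may ionise C1–O (dehydration or epimerisation of the tertiary carbinol), add across the chain alkene, or promote a selenium-assisted 1,2-shift between C3 and C4. Fallback: cleave the diacetal before the chain and the ordinary tertiary alcohol exist. The fallback sets out from 11 and returns at 17.
- Aqueous CF3CO2H on 11, where C1–O is deactivated by the ester, gives the triol ester F6.
- TBSOTf and 2,6-lutidine give the 4,5-bis(tert-butyldimethylsilyl) ether ester F7.
- LiAlH4 gives the silylated diol F8.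
- TsCl/Et3N gives its primary tosylate F9, and K2CO3 in MeOH the silylated spiro-epoxide F10.
- Opening with 15 and CuI gives the silylated coupling product F11.
- Tetrabutylammonium fluoride in THF frees 17.

Step 5. What may go wrong: E2 loss of the axial triflate (two antiperiplanar hydrogens) may outrun the substitution, or the displacement may be retarded by the neighbouring acetal oxygen. Fallback: abandon the discrete sulfonate for a redox condensation. From 9, N-(phenylselanyl)phthalimide and PBu3 in THF activate the 3-OH as an oxyphosphonium ion that is displaced by selenolate within the same ion pair, with inversion, giving 11 directly. No new compound is made.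

Step 10. What may go wrong: the selenenic acid or residual oxidant may react with the two alkenes of the free triol (epoxidation, hydroxyselenation), or regiocontrol may be lost. Fallback: run the elimination on a protected substrate with a periodate oxidant and desilylate last. The fallback sets out from 11, follows the fallback of step 9 as far as F11, and returns at 19. NaIO4 and NaHCO3 in aqueous THF–MeOH (possible here because no free diol is present) oxidise F11 to the silylated selenoxide F12. F12 eliminates at room temperature to the 4,5-bis(tert-butyldimethylsilyl) ether of the target F13, and tetrabutylammonium fluoride then gives 19.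

## Further compounds

F1 | step 8 | (1S,3R,4R,5R)-1-(hydroxymethyl)-4,5-O-BDA-cyclohexane-1,3-diol | OC[C@]1(O)C[C@@H](O)[C@H]2O[C@](C)(OC)[C@@](C)(OC)O[C@@H]2C1
F2 | step 8 | primary p-toluenesulfonate of F1 | Cc4ccc(cc4)S(=O)(=O)OC[C@]1(O)C[C@@H](O)[C@H]2O[C@](C)(OC)[C@@](C)(OC)O[C@@H]2C1
F3 | step 8 | 1,7-anhydro spiro-epoxide of F1 with free axial 3-OH | C4O[C@]45C[C@@H](O)[C@H]2O[C@](C)(OC)[C@@](C)(OC)O[C@@H]2C5
F4 | step 8 | 1-[(E)-heptadec-12-en-1-yl]-4,5-O-BDA-cyclohexane-1,3-diol (1-OH and 3-OH cis, axial) | CCCC/C=C/CCCCCCCCCCC[C@]1(O)C[C@@H](O)[C@H]2O[C@](C)(OC)[C@@](C)(OC)O[C@@H]2C1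
F5 | step 8 | 3-O-trifluoromethanesulfonate of F4 | CCCC/C=C/CCCCCCCCCCC[C@]1(O)C[C@@H](OS(=O)(=O)C(F)(F)F)[C@H]2O[C@](C)(OC)[C@@](C)(OC)O[C@@H]2C1
F0 | step 5 | none | none
F6 | step 9 | methyl 1,4,5-trihydroxy-3-(phenylselanyl)cyclohexane-1-carboxylate (quinic numbering; 1-OH, 4-OH up; 5-OH, 3-SePh down) | COC(=O)[C@]1(O)C[C@H]([Se]c2ccccc2)[C@@H](O)[C@H](O)C1
F7 | step 9 | 4,5-bis-O-(tert-butyldimethylsilyl) ether of F6 | COC(=O)[C@]1(O)C[C@H]([Se]c2ccccc2)[C@@H](O[Si](C)(C)C(C)(C)C)[C@H](O[Si](C)(C)C(C)(C)C)C1
F8 | step 9 | 1-(hydroxymethyl)-3-(phenylselanyl)-4,5-bis(tert-butyldimethylsilyloxy)cyclohexan-1-ol | OC[C@]1(O)C[C@H]([Se]c2ccccc2)[C@@H](O[Si](C)(C)C(C)(C)C)[C@H](O[Si](C)(C)C(C)(C)C)C1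
F9 | step 9 | primary p-toluenesulfonate of F8 | Cc4ccc(cc4)S(=O)(=O)OC[C@]1(O)C[C@H]([Se]c2ccccc2)[C@@H](O[Si](C)(C)C(C)(C)C)[C@H](O[Si](C)(C)C(C)(C)C)C1
F10 | step 9 | 1,7-anhydro spiro-epoxide of F8 | C4O[C@]45C[C@H]([Se]c2ccccc2)[C@@H](O[Si](C)(C)C(C)(C)C)[C@H](O[Si](C)(C)C(C)(C)C)C5
F11 | step 9 | 1-[(E)-heptadec-12-en-1-yl]-3-(phenylselanyl)-4,5-bis(tert-butyldimethylsilyloxy)cyclohexan-1-ol | CCCC/C=C/CCCCCCCCCCC[C@]1(O)C[C@H]([Se]c2ccccc2)[C@@H](O[Si](C)(C)C(C)(C)C)[C@H](O[Si](C)(C)C(C)(C)C)C1
F12 | step 10 | selenoxide of F11 | CCCC/C=C/CCCCCCCCCCC[C@]1(O)C[C@H]([Se](=O)c2ccccc2)[C@@H](O[Si](C)(C)C(C)(C)C)[C@H](O[Si](C)(C)C(C)(C)C)C1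
F13 | step 10 | 4,5-bis-O-(tert-butyldimethylsilyl) ether of 19 | CCCC/C=C/CCCCCCCCCCC[C@]1(O)C=C[C@@H](O[Si](C)(C)C(C)(C)C)[C@H](O[Si](C)(C)C(C)(C)C)C1
A1 | alternative 1 | (4R,5R)-4,5-O-BDA-4,5-dihydroxycyclohex-2-en-1-one | O=C1C=C[C@H]2O[C@](C)(OC)[C@@](C)(OC)O[C@@H]2C1
A2 | alternative 1 | (E)-heptadec-12-en-1-ylmagnesium bromide | CCCC/C=C/CCCCCCCCCCC[Mg]Br
A3 | alternative 1 | 4,5-O-BDA derivative of 19 (chain equatorial, 1-OH cis to O4) | CCCC/C=C/CCCCCCCCCCC[C@]1(O)C=C[C@H]2O[C@](C)(OC)[C@@](C)(OC)O[C@@H]2C1
A4 | alternative 1 | C1 epimer of A3 (chain axial, 1-OH trans to O4) | CCCC/C=C/CCCCCCCCCCC[C@@]1(O)C=C[C@H]2O[C@](C)(OC)[C@@](C)(OC)O[C@@H]2C1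
A5 | alternative 2 | (−)-shikimic acid, (3R,4S,5R)-3,4,5-trihydroxycyclohex-1-ene-1-carboxylic acid | OC(=O)C1=C[C@@H](O)[C@@H](O)[C@H](O)C1
A6 | alternative 2 | 1-[(E)-heptadec-12-en-1-yl]-4,5-O-BDA-cyclohex-1-en-3-ol (3-OH cis to O4) | CCCC/C=C/CCCCCCCCCCCC1=C[C@@H](O)[C@H]2O[C@](C)(OC)[C@@](C)(OC)O[C@@H]2C1
A7 | alternative 2 | 1,2-epoxide of A6, oxirane syn to 3-OH | CCCC/C=C/CCCCCCCCCCC[C@]12O[C@H]1[C@@H](O)[C@H]3O[C@](C)(OC)[C@@](C)(OC)O[C@@H]3C2
A8 | alternative 3 | 4-[(E)-heptadec-12-en-1-yl]phenol | CCCC/C=C/CCCCCCCCCCCc1ccc(O)cc1
A9 | alternative 3 | 4-[(E)-heptadec-12-en-1-yl]-4-hydroxycyclohexa-2,5-dien-1-one | CCCC/C=C/CCCCCCCCCCCC1(O)C=CC(=O)C=C1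
A10 | alternative 3 | (R)-4-[(E)-heptadec-12-en-1-yl]-4-hydroxycyclohex-2-en-1-one | CCCC/C=C/CCCCCCCCCCC[C@]1(O)C=CC(=O)CC1
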